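**Retrosynthetic overview**

- The strategy rests on the fact that the target is one flavan-4-ol taken twice (2 × C17H18O5 − 2 H − H2O). The quaternary C8(OMe) of the dienone ring, para to the C5 carbonyl, is bonded to C6'' of the intact aromatic A ring, ortho to O5''. O5'' sits on the neighbouring ketal carbon C8a, and the C4=C4a alkene marks where a 4-OH has left.
- The 4''-alcohol is inverted last (Mitsunobu, methanolysis). Before that, the central dihydrobenzofuran ring (C8–C6'' and C8a–O5'') is cut back to two copies of (2S,4S)-5-hydroxy-7,8-dimethoxyflavan-4-ol by a dearomative para–ortho oxidative dimerisation.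
- The monomer comes from cis reduction of (2S)-5-hydroxy-7,8-dimethoxyflavanone, itself from asymmetric 1,4-addition of phenylboronic acid to 5,7,8-trimethoxychromone and peri O-demethylation.
- The chromone comes from 3,4,5-trimethoxyphenol through 2'-hydroxy-3',4',6'-trimethoxyacetophenone and its enaminone.
- Ring order: the pyranone ring is closed once and serves both halves; the dihydrobenzofuran ring is closed last.

Key step: step 9

Remark: flavan numbering is used (unprimed = dienone half, doubly primed = aromatic half). The target is taken as the (2S,8S,8aS,2''S,4''R) isomer, i.e. 2'',4''-trans with the 8a-aryloxy group trans to the 2-phenyl group. In step 6 the ligand antipode is assumed to be matched to the 2S product and checked by CD.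

**Route**

Step 1
Reactants: 1 3,4,5-trimethoxyphenol
Product: 2 1,2,3,5-tetramethoxybenzene
Conditions: MeI, K2CO3, acetone, reflux
Reagents that add atoms: iodomethane, CI
Why: Williamson ether synthesis on the phenoxide, the only nucleophilic site, should give the symmetrical tetramethyl ether.

Step 2
Reactants: 2 1,2,3,5-tetramethoxybenzene
Product: 3 2',3',4',6'-tetramethoxyacetophenone
Conditions: AcCl (1.1 equiv), AlCl3 (1.1 equiv), CH2Cl2, −10 to 0 °C; ice/HCl
Reagents that add atoms: acetyl chloride, CC(=O)Cl
Why: Friedel–Crafts acylation at one of the two free positions, which are equivalent by symmetry and each ortho/para to three methoxy groups, so a single ketone is expected and the acetyl group deactivates the ring against a second acylation.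

Step 3
Reactants: 3 2',3',4',6'-tetramethoxyacetophenone
Product: 4 2'-hydroxy-3',4',6'-trimethoxyacetophenone
Conditions: BCl3 (1.1 equiv), CH2Cl2, −78 to 0 °C; H2O
Reagents that add atoms: none
Why: Chelation-directed ether cleavage by carbonyl-bound BCl3 should take the 2'-methoxy group, which is buttressed between the acetyl and 3'-methoxy groups, twisted out of the ring plane and therefore the more basic of the two ortho ethers; the regiochemistry would be confirmed by NOE (H-5' to two methoxy groups) and by comparison with the isomeric 6'-hydroxy-2',3',4'-trimethoxyacetophenone obtainable by direct acetylation of 1.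

Step 4
Reactants: 4 2'-hydroxy-3',4',6'-trimethoxyacetophenone
Product: 5 (E)-3-(dimethylamino)-1-(2-hydroxy-3,4,6-trimethoxyphenyl)prop-2-en-1-one
Conditions: Me2NCH(OMe)2 (2 equiv), toluene, 100 °C
Reagents that add atoms: N,N-dimethylformamide dimethyl acetal, COC(OC)N(C)C
Why: Condensation of the methyl ketone with the amide acetal (loss of two methanol) gives the E-enaminone and brings in the future C2.

Step 5
Reactants: 5 (E)-3-(dimethylamino)-1-(2-hydroxy-3,4,6-trimethoxyphenyl)prop-2-en-1-one
Product: 6 5,7,8-trimethoxychromone
Conditions: conc. HCl, CH2Cl2, 40 °C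
Reagents that add atoms: none
Why: Acid-promoted 6-endo addition of the phenol to the enaminone β-carbon followed by elimination of dimethylamine closes the pyranone ring (enaminone route to chromones).

Step 6
Reactants: 6 5,7,8-trimethoxychromone; 7 phenylboronic acid
Product: 8 (2S)-5,7,8-trimethoxyflavanone
Conditions: Pd(OCOCF3)2 (5 mol%), t-BuPyOx (6 mol%, antipode giving 2S), NH4PF6 (30 mol%), H2O (5 equiv), ClCH2CH2Cl, 60 °C
Reagents that add atoms: none
Why: Catalytic asymmetric conjugate addition of an arylpalladium(II) species to the chromone C2=C3 bond and protonolysis of the Pd enolate, in which the pyridine-oxazoline ligand selects the enantiotopic face and so sets C2 as S (the ligand antipode that delivers 2S would be fixed on a small scale by CD of the flavanone).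

Step 7
Reactants: 8 (2S)-5,7,8-trimethoxyflavanone
Product: 9 (2S)-5-hydroxy-7,8-dimethoxyflavanone
Conditions: BCl3 (1.2 equiv), CH2Cl2, −78 to −20 °C; H2O
Reagents that add atoms: none
Why: Chelation-directed demethylation, in which BCl3 held between the C4 carbonyl and the peri 5-methoxy oxygen cleaves only that ether, under cold base-free conditions that avoid the chalcone ring-opening that would racemise C2.

Step 8
Reactants: 9 (2S)-5-hydroxy-7,8-dimethoxyflavanone
Product: 10 (2S,4S)-5-hydroxy-7,8-dimethoxyflavan-4-ol
Conditions: NaBH4, THF/MeOH, −10 to 0 °C; pH 7 buffer, no acid; used at once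
Reagents that add atoms: none
Why: Borohydride reduction of the flavanone half-chair (2-phenyl equatorial) by axial hydride delivery should give the equatorial 2,4-cis alcohol (4S), the usual outcome for flavanones, and the neutral work-up protects this easily ionised ortho-hydroxybenzylic alcohol.

Step 9
Reactants: 10 (2S,4S)-5-hydroxy-7,8-dimethoxyflavan-4-ol (two molecules: one is oxidised, one serves as the arene nucleophile)
Product: 12 4''-epi-6''-demethoxyneocalycopterone (2'',4''-cis alcohol), via C8–C6''-linked 8-aryl-8-methoxycyclohexadienone 11 (not isolated)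
Conditions: PhI(OAc)2 (0.52 equiv, slow addition), 10 at 0.3 M, (CF3)2CHOH/CH2Cl2 1:4, NaHCO3 (s), −40 to 0 °C
Reagents that add atoms: none
Why: Proposed new method: PhI(OAc)2 exchanges a ligand for the 5-OH of one molecule of 10 and heterolysis gives a phenoxenium ion that is best written as the C8 oxocarbenium of a cross-conjugated dienone, because the 7-OMe and O1 donors tie up C6 and C4a as the α-carbons of two vinylogous esters; the only C–H carbon of a second, unoxidised molecule (C6'', ortho/para to three oxygens) adds to C8 and rearomatises to give 11. The freed 5''-OH then closes the dihydrobenzofuran ring by 5-exo-trig oxa-Michael addition to C8a, and the resulting enol loses the C4 hydroxyl as water (vinylogous β-elimination, or equivalently ionisation at C4 and capture of the O1-stabilised cation at C8a), which makes the closure irreversible and leaves the C4=C4a enone. The closest known reactions are para–ortho oxidative phenol dimerisations closed by oxa-Michael addition (Pummerer's ketone, usnic acid) and iodine(III) couplings of 4-methoxyphenols with electron-rich arenes in fluoroalcohols; ipso attack at a methoxy-bearing para carbon and termination by loss of a benzylic hydroxyl are the untested extensions. C8 is set by approach of the arene to the face of the flat oxidised ring opposite the C2 phenyl and C4 hydroxyl of that half (substrate control, expected to be moderate, with the C8/C8a epimer removed by chromatography), and C8a follows from C8 because the five-membered ring can only be cis-fused, which places the aryloxy group axial (anomeric) and trans to the equatorial phenyl. Site selectivity comes from the substrate: C6'' is the sole nucleophilic carbon, closure at the other β-carbon C7 can only revert (aryloxide is a far better leaving group than methoxide and no hydroxyl is placed to be expelled), the product has no free phenol left to oxidise, and the buffered cold medium spares the benzylic alcohols.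

Step 10
Reactants: 12 4''-epi-6''-demethoxyneocalycopterone
Product: 13 4''-O-(4-nitrobenzoyl)-6''-demethoxyneocalycopterone (2'',4''-trans ester)
Conditions: 4-O2NC6H4CO2H, PPh3, DIAD, THF, 0 °C to rt
Reagents that add atoms: 4-nitrobenzoic acid, O=C(O)c1ccc(cc1)[N+](=O)[O-]
Why: Mitsunobu reaction at the only free hydroxyl, in which SN2 displacement of the oxyphosphonium by 4-nitrobenzoate inverts C4'' from S to R, and any ionisation of this electron-rich benzylic centre should be captured axially to give the same trans ester.

Step 11
Reactants: 13 4''-O-(4-nitrobenzoyl)-6''-demethoxyneocalycopterone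
Product: 14 6''-demethoxyneocalycopterone
Conditions: K2CO3 (0.3 equiv), MeOH/CH2Cl2, 0 °C, 30 min
Reagents that add atoms: none
Why: Base-catalysed methanolysis of the activated ester with retention at C4''; in methanol any exchange at the C7 vinylogous methyl ester is degenerate, and the short cold exposure should spare the ketal and the enone.

**Compound list**

1 | 3,4,5-trimethoxyphenol | COc1cc(O)cc(OC)c1OC | starting material
2 | 1,2,3,5-tetramethoxybenzene | COc1cc(OC)c(OC)c(OC)c1 | intermediate
3 | 2',3',4',6'-tetramethoxyacetophenone | CC(=O)c1c(OC)c(OC)c(OC)cc1OC | intermediate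
4 | 2'-hydroxy-3',4',6'-trimethoxyacetophenone | CC(=O)c1c(O)c(OC)c(OC)cc1OC | intermediate
5 | (E)-3-(dimethylamino)-1-(2-hydroxy-3,4,6-trimethoxyphenyl)prop-2-en-1-one | CN(C)/C=C/C(=O)c1c(O)c(OC)c(OC)cc1OC | intermediate
6 | 5,7,8-trimethoxychromone (5,7,8-trimethoxy-4H-chromen-4-one) | COc1cc(OC)c2C(=O)C=COc2c1OC | intermediate
7 | phenylboronic acid | OB(O)c1ccccc1 | starting material
8 | (2S)-5,7,8-trimethoxyflavanone | COc1cc(OC)c2C(=O)C[C@@H](c3ccccc3)Oc2c1OC | intermediate
9 | (2S)-5-hydroxy-7,8-dimethoxyflavanone | COc1cc(O)c2C(=O)C[C@@H](c3ccccc3)Oc2c1OC | intermediate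
10 | (2S,4S)-5-hydroxy-7,8-dimethoxyflavan-4-ol (2,4-cis monomer) | COc1cc(O)c2[C@@H](O)C[C@@H](c3ccccc3)Oc2c1OC | intermediate
11 | (2S,4S,8S)-8-[(2''S,4''S)-4'',5''-dihydroxy-7'',8''-dimethoxyflavan-6''-yl]-4-hydroxy-7,8-dimethoxy-2-phenyl-3,4-dihydro-2H-chromen-5(8H)-one (C8–C6''-linked 8-aryl-8-methoxycyclohexadienone; aryl on the face opposite the 2-phenyl) | COC1=CC(=O)C2=C(O[C@H](c3ccccc3)C[C@@H]2O)[C@]1(OC)c1c(O)c2c(c(OC)c1OC)O[C@H](c1ccccc1)C[C@@H]2O | intermediate
12 | 4''-epi-6''-demethoxyneocalycopterone, (2S,8S,8aS,2''S,4''S): cis-fused dihydrobenzofuran ketal, 2'',4''-cis alcohol | COC1=CC(=O)C2=CC[C@@H](c3ccccc3)O[C@]23Oc2c4c(c(OC)c(OC)c2[C@]13OC)O[C@H](c1ccccc1)C[C@@H]4O | intermediate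
13 | 4''-O-(4-nitrobenzoyl)-6''-demethoxyneocalycopterone, (2S,8S,8aS,2''S,4''R): 2'',4''-trans ester | COC1=CC(=O)C2=CC[C@@H](c3ccccc3)O[C@]23Oc2c4c(c(OC)c(OC)c2[C@]13OC)O[C@H](c1ccccc1)C[C@H]4OC(=O)c1ccc(cc1)[N+](=O)[O-] | intermediate
14 | 6''-demethoxyneocalycopterone, (2S,8S,8aS,2''S,4''R) | COC1=CC(=O)C2=CC[C@@H](c3ccccc3)O[C@]23Oc2c4c(c(OC)c(OC)c2[C@]13OC)O[C@H](c1ccccc1)C[C@H]4O | target

**Step count**

Total step count: 11. Longest linear sequence: 11 steps (1 to 14; 7 enters in step 6).

**Steps most likely to fail**

1. Step 9 (proposed new method).
   - What may go wrong: the oxidised ring may be captured at C8 by acetate, fluoroalcohol or traces of water and collapse to the 5,8-quinone with loss of methanol. The arene may instead bond at C6 and rearomatise to a 6,6''-biaryl. The benzylic C4–OH may ionise in the fluoroalcohol and alkylate a second molecule. Face selectivity at C8 may be low.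
   - Fallback (sets out from 10, comes back at 12): oxidation is separated from bond formation. One portion of 10 is oxidised with PhI(OAc)2 in methanol over NaHCO3 at −20 °C, the routine conversion of a 4-methoxyphenol into its quinone monoketal, and the product (2S,4S)-4-hydroxy-7,8,8-trimethoxy-2-phenyl-3,4-dihydro-2H-chromen-5(8H)-one F1 is isolated. F1 is then combined with an excess of 10 in (CF3)2CHOH/CH2Cl2 at −40 °C with a catalytic Brønsted acid (diphenyl phosphate or an acidic clay). Both operations belong to established classes (iodine(III) ketalisation of 4-methoxyphenols; acid-promoted arylation of quinone monoketals in fluoroalcohols), but substitution at the ketal carbon itself is not the usual site for that arylation. It is expected here because the two carbons α to the carbonyl, through which quinone monoketals normally take up arenes, are α-carbons of vinylogous esters and one of them (C4a) is fully substituted. Loss of methanol from the ketal regenerates the C8 oxocarbenium with no oxidant or acetate present, so that substitution by C6'' should give 11 and, after closure, 12.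

2. Step 10.
   - What may go wrong: the oxyphosphonium of this hindered, peri-flanked and electron-rich benzylic alcohol may eliminate to the flav-3-ene, ionise with loss of stereospecificity, or react slowly while the phosphine adds to the enone.
   - Fallback (sets out from 10, comes back at 14): C4 is inverted before the union. The phenol of 10 is silylated selectively (TBSCl, imidazole, DMF, 0 °C) to (2S,4S)-5-(tert-butyldimethylsilyloxy)-7,8-dimethoxyflavan-4-ol F2. Mitsunobu reaction with 4-nitrobenzoic acid (PPh3, DIAD, THF), a well-tried inversion of simple cis-flavan-4-ols, gives (2S,4R)-5-(tert-butyldimethylsilyloxy)-7,8-dimethoxyflavan-4-yl 4-nitrobenzoate F3. K2CO3 in methanol removes the ester and the aryl silyl ether to give the trans monomer (2S,4R)-5-hydroxy-7,8-dimethoxyflavan-4-ol F4. Under the conditions of step 9, F4 should give, through the (4R,4''R)-dienone F5 (not isolated), the target 14 directly, so steps 10 and 11 fall away; the hydroxyl expelled from the oxidised half is then 4R, which changes nothing in the product.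

3. Step 6.
   - What may go wrong: the electron-rich chromone, a doubly donor-substituted vinylogous ester with a peri methoxy group, may insert too slowly, so that protodeboronation of 7 dominates or enantioselectivity is insufficient.
   - Fallback (sets out from 4, comes back at 8): Claisen–Schmidt condensation of 4 with benzaldehyde (KOH, EtOH) gives 2'-hydroxy-3',4',6'-trimethoxychalcone F6. Intramolecular oxa-Michael addition (NaOAc, EtOH, reflux) gives racemic 5,7,8-trimethoxyflavanone F7. Preparative chromatography on a polysaccharide chiral stationary phase then delivers 8, and the antipode (2R)-5,7,8-trimethoxyflavanone F8 is set aside (it can be returned to F7 through base-induced ring opening and reclosure).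

Further compounds
F1 | step 9 | (2S,4S)-4-hydroxy-7,8,8-trimethoxy-2-phenyl-3,4-dihydro-2H-chromen-5(8H)-one (quinone monoketal of 10) | COC1=CC(=O)C2=C(O[C@H](c3ccccc3)C[C@@H]2O)C1(OC)OC
F2 | step 10 | (2S,4S)-5-(tert-butyldimethylsilyloxy)-7,8-dimethoxyflavan-4-ol | COc1cc(O[Si](C)(C)C(C)(C)C)c2[C@@H](O)C[C@@H](c3ccccc3)Oc2c1OC
F3 | step 10 | (2S,4R)-5-(tert-butyldimethylsilyloxy)-7,8-dimethoxyflavan-4-yl 4-nitrobenzoate | COc1cc(O[Si](C)(C)C(C)(C)C)c2[C@H](OC(=O)c3ccc(cc3)[N+](=O)[O-])C[C@@H](c4ccccc4)Oc2c1OC
F4 | step 10 | (2S,4R)-5-hydroxy-7,8-dimethoxyflavan-4-ol (2,4-trans monomer) | COc1cc(O)c2[C@H](O)C[C@@H](c3ccccc3)Oc2c1OC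
F5 | step 10 | (4R,4''R)-dienone (C4 and C4'' epimer of 11) | COC1=CC(=O)C2=C(O[C@H](c3ccccc3)C[C@H]2O)[C@]1(OC)c1c(O)c2c(c(OC)c1OC)O[C@H](c1ccccc1)C[C@H]2O
F6 | step 6 | 2'-hydroxy-3',4',6'-trimethoxychalcone | O=C(/C=C/c1ccccc1)c1c(O)c(OC)c(OC)cc1OC
F7 | step 6 | racemic 5,7,8-trimethoxyflavanone | COc1cc(OC)c2C(=O)CC(c3ccccc3)Oc2c1OC
F8 | step 6 | (2R)-5,7,8-trimethoxyflavanone | COc1cc(OC)c2C(=O)C[C@H](c3ccccc3)Oc2c1OC
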